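A factor in monomer in chains between two stopping times is not a factor in chain length: the average divides by the chains begun, and the earlier readings do not show that count.

| setting | Wednesday's | oak | elm |
|---|---|---|---|
| free monomer | 2.2 M (fed, over 4.0 min) | 1.6 M (fed, over 4.0 min) | 1.6 M (fed, over 4.0 min) |
| pre-initiator | 82 mM | 82 mM | 82 mM |
| remark | run made earlier; the fed solution adds 0.20 times the starting volume | the fed solution adds 0.20 times the starting volume | the fed solution adds 0.20 times the starting volume |
| time |  | 4.0 min | 2.0 min |

- which of the two ends with the longer chains by the average number of monomer units in a chain (chains begun, living or dead) ("neither" if they lie within 10%) (oak / elm / neither)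
- average number of monomer units in a chain (chains begun, living or dead) at the end, oak
- average number of monomer units in a chain (chains begun, living or dead) at the end, elm

- amounts are per litre of the starting volume; all of the dose is in the solution fed
- the average divides the monomer in chains by the number of chains begun, living and dead together
- the analysis behind the earlier runs scatters by 1 percentage point, standard deviation
- percentages count the whole charge, also what has not yet gone in
- the earlier runs do not show the number of chains; that part of a forecast is a guess

Elm has the recipe of oak and stops at half of its time, so the question is how length grows along one feed.

Wednesday's run (percent of the free monomer charged)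

| time / min | monomer in chains / % | free monomer / % |
|---|---|---|
| 0.333 | 0.2 | 8.4 |
| 0.500 | 0.5 | 11.6 |
| 0.667 | 1.2 | 16.5 |
| 1.00 | 0.2 | 23.8 |
| 1.50 | 3.4 | 34.7 |
| 2.50 | 20.3 | 44.7 |
| 4.00 | 66.0 | 34.4 |

(scatter of a reading: 1 percentage point)

Wednesday's run has a larger charge, but its fractions of the charge can still give a shape. Before 1.50 min monomer in chains reads no more than 1.2% against a scatter of 1 percentage point, so the logarithms start at 3.4% at 1.50 min and end at 66.0% at 4.00 min. That is 1.29 powers of ten in fraction over 0.426 in time. Their quotient, 3.02, a reading that carries that scatter, is the time exponent, the slope of log fraction in chains against log time.

Taking this exponent over to oak and elm is my assumption. Doubling the time then multiplies monomer in chains by 8.13. Free monomer in Wednesday's run stays between 34.4% and 44.7% over that stretch, so the pseudo-first-order constant, rate over free monomer, follows the exponent less one. If every growing chain adds monomer equally, the chain count rises by 4.07. My reckoning therefore puts oak at twice the length of elm, beyond the margin of 10%, and gives no absolute length.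

The forecast names oak, with 37 for oak and 12 for elm, adding “Chain count is a guess”.

The flask gives oak, with 27.2 for oak and 9.62 for elm.

    pre-initiator ⇌ initiator (K = 7.50, k = 0.00820 s⁻¹)
    free monomer + initiator → living end + monomer in chains (k = 0.00890 M⁻¹ s⁻¹)
    free monomer + living end → monomer in chains + living end, rate k3*[living end]*[free monomer] (k = 0.460 M⁻¹ s⁻¹)

Oak's length is 2.83 times elm's, not the reckoned 2.00, while its monomer in chains, 59.9% against 7.05% for elm, is up 8.50 times against the reckoned 8.13. Continued from oak's end as an estimate, the exponent gives the whole charge in chains at 4.74 min. The flask of oak read at 10 min holds 99.9% in chains, with an average length of 35.9.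

All runs come from a simulation on assumed constants, and the scatter is random.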